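The quinone ring is disconnected at C1–C8a, the bond from the carbonyl carbon beside the side-chain carbon C2 to the ring-fusion carbon. Since that ring carries oxygen at C1 and C4, hydrogen at C3 and one substituent at C2, it maps onto a Dötz benzannulation: an aryl(methoxy)carbene chromium complex supplies C4 and the dioxygenated benzene ring, a terminal (R)-propargylic silyl ether supplies C3, C2 and the side chain, and one CO ligand becomes C1. In one operation these merge into a chromium-bound dienylketene whose electrocyclisation forges C1–C8a; oxidative work-up delivers the quinone. The stereocentre comes from a Midland ynone reduction; deprotection and butyrylation finish.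

Key step: step 7

Remark: the 5,8-dihydroxy-1,4-naphthoquinone core equilibrates rapidly between its two ring tautomers, so after deprotection a quinone drawn in either ring is the same compound; the target is the butanoate of (R)-shikonin.

Step 1
Reactants: 1 hydroquinone
Product: 2 1,4-bis(methoxymethoxy)benzene
Conditions: NaH, MOMCl, DMF, 0 °C to rt
Reagents that add atoms: chloromethyl methyl ether (MOMCl), COCCl
Why: Williamson O-alkylation of the bis-phenoxide installs two acetal groups that later direct ortho-lithiation and come off in mild acid.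

Step 2
Reactants: 2 1,4-bis(methoxymethoxy)benzene; 3 chromium hexacarbonyl
Product: 6 pentacarbonyl{[2,5-bis(methoxymethoxy)phenyl](methoxy)methylidene}chromium, via 2,5-bis(methoxymethoxy)phenyllithium 4 (not isolated), via lithium acylpentacarbonylchromate 5 (not isolated)
Conditions: n-BuLi, THF, 0 °C to rt; Cr(CO)6, THF, 0 °C to rt; concentrate; Me3OBF4, CH2Cl2, 0 °C
Reagents that add atoms: trimethyloxonium tetrafluoroborate, C[O+](C)C.F[B-](F)(F)F
Why: Fischer carbene synthesis, in which acetal-directed ortho-lithiation gives the aryllithium, this adds to a CO ligand, and the resulting acylate is O-methylated faster than the acetals can react.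

Step 3
Reactants: 7 4-methylpent-3-enoic acid
Product: 9 N-methoxy-N,4-dimethylpent-3-enamide, via 1-(4-methylpent-3-enoyl)imidazole 8 (not isolated)
Conditions: CDI, CH2Cl2, rt; then MeNHOMe·HCl, rt
Reagents that add atoms: N,O-dimethylhydroxylamine hydrochloride, CNOC.Cl
Why: Acyl imidazolide formation and aminolysis (Weinreb amide synthesis) run under near-neutral conditions that should keep the alkene out of conjugation.

Step 4
Reactants: 9 N-methoxy-N,4-dimethylpent-3-enamide; 10 ethynylmagnesium bromide
Product: 12 6-methylhept-5-en-1-yn-3-one, via bromomagnesium hemiaminal adduct 11 (not isolated)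
Conditions: HC≡CMgBr (2.5 equiv), THF, −10 to 0 °C; inverse quench into cold aq. NaHSO4
Reagents that add atoms: none
Why: Weinreb ketone synthesis, in which the chelated tetrahedral adduct blocks over-addition and the acidic inverse quench protonates the released amine before it can add to the ynone.

Step 5
Reactants: 12 6-methylhept-5-en-1-yn-3-one
Product: 14 (R)-6-methylhept-5-en-1-yn-3-ol, via B-alkoxy-9-borabicyclononane 13 (not isolated)
Conditions: B-isopinocampheyl-9-borabicyclo[3.3.1]nonane from (+)-α-pinene ((R)-Alpine-Borane), neat, rt; then MeCHO; then H2NCH2CH2OH, Et2O, 0 °C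
Reagents that add atoms: none
Why: Midland reduction, in which hydride passes from the pinanyl C–H through a boat-like six-membered transition state with the slim ethynyl group next to the pinanyl methyl, so the (R)-reagent should give the (R)-1-alkyn-3-ol, and the trialkylborane leaves the trisubstituted alkene alone.

Step 6
Reactants: 14 (R)-6-methylhept-5-en-1-yn-3-ol
Product: 15 (R)-tert-butyl[(6-methylhept-5-en-1-yn-3-yl)oxy]dimethylsilane
Conditions: TBSCl, imidazole, DMF, rt
Reagents that add atoms: tert-butyldimethylsilyl chloride, CC(C)(C)[Si](C)(C)Cl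
Why: Silylation of the secondary alcohol, needed because a free propargylic hydroxyl would trap the ketene of step 7 as a lactone, whereas the silyl ether is inert and a poor leaving group.

Step 7
Reactants: 6 pentacarbonyl{[2,5-bis(methoxymethoxy)phenyl](methoxy)methylidene}chromium; 15 (R)-tert-butyl[(6-methylhept-5-en-1-yn-3-yl)oxy]dimethylsilane
Product: 18 2-[(1R)-1-(tert-butyldimethylsilyloxy)-4-methylpent-3-enyl]-5,8-bis(methoxymethoxy)naphthalene-1,4-dione, via chromium-bound dienylketene 16 (not isolated), via tricarbonylchromium naphthol complex 17 (not isolated)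
Conditions: THF (0.05 M), 50 °C, argon; then (NH4)2Ce(NO3)6, MeCN/H2O, 0 °C
Reagents that add atoms: water, O
Why: Loss of one CO from 6 (eased by chelation of the ortho acetal oxygen) lets the alkyne of 15 insert with its CH terminus bonding to the carbene carbon, a CO ligand then inserts to give the chromium-bound (E)-dienylketene 16, and 6π-electrocyclisation joins the ketene carbon (future C1) to the free ortho carbon of the aryl ring (future C8a) before tautomerisation to naphthol complex 17. The closest known reaction type is the Dötz benzannulation of aryl(methoxy)carbene pentacarbonylchromium complexes with terminal alkynes, propargylic silyl ethers included, followed by oxidation with tetravalent cerium to the 1,4-quinone. The one ring closed is the six-membered quinone ring, by disrotatory 6π-electrocyclic closure of the dienylketene, with an aromatic C=C of the aryl ring as the third π bond. No stereocentre is created, and the existing silyloxy-bearing carbon lies outside the reacting π system, carries a poor leaving group and should not epimerise under these neutral conditions. The step needs four selectivities: insertion regiochemistry (the bulky silyloxyalkyl group stays away from the carbene carbon and so ends beside the CO-derived C1, as is general for terminal alkynes), CO insertion over indene formation (chromium, THF, moderate temperature), closure at the only unsubstituted ortho position, and oxidation of the phenol/methoxy ring instead of the bis-acetal ring. (NH4)2Ce(NO3)6 strips the chromium and converts the 4-methoxynaphthol into the quinone, water supplying the C4 oxygen as methanol leaves.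

Step 8
Reactants: 18 2-[(1R)-1-(tert-butyldimethylsilyloxy)-4-methylpent-3-enyl]-5,8-bis(methoxymethoxy)naphthalene-1,4-dione
Product: 19 (R)-shikonin, 5,8-dihydroxy-2-[(1R)-1-hydroxy-4-methylpent-3-enyl]naphthalene-1,4-dione
Conditions: 3 M aq. HCl, THF/i-PrOH, 0 °C to rt, argon, dark
Reagents that add atoms: none
Why: Acid hydrolysis should cleave the two aryl acetals (peri to the quinone carbonyls, giving hydrogen-bonded phenols) and the secondary silyl ether at its Si–O bond, so the C–O bond at the stereocentre is never broken.

Step 9
Reactants: 19 (R)-shikonin; 20 butyric acid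
Product: 21 butylshikonin
Conditions: DCC, DMAP (cat.), CH2Cl2, 0 °C to rt
Reagents that add atoms: none
Why: Steglich esterification should acylate only the side-chain alcohol, because the two peri-phenols are tied up in hydrogen bonds to the quinone carbonyls, and acylation on oxygen retains the (R) configuration.

Compound list
1 | hydroquinone | Oc1ccc(O)cc1 | starting material
2 | 1,4-bis(methoxymethoxy)benzene | COCOc1ccc(OCOC)cc1 | intermediate
3 | chromium hexacarbonyl, Cr(CO)6 | O=C=[Cr](=C=O)(=C=O)(=C=O)(=C=O)=C=O | starting material
4 | 2,5-bis(methoxymethoxy)phenyllithium (not isolated) | COCOc1ccc(OCOC)c([Li])c1 | intermediate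
5 | lithium [2,5-bis(methoxymethoxy)benzoyl]pentacarbonylchromate (not isolated) | [Li+].[O-]C(c1cc(OCOC)ccc1OCOC)=[Cr](=C=O)(=C=O)(=C=O)(=C=O)=C=O | intermediate
6 | pentacarbonyl{[2,5-bis(methoxymethoxy)phenyl](methoxy)methylidene}chromium | COC(c1cc(OCOC)ccc1OCOC)=[Cr](=C=O)(=C=O)(=C=O)(=C=O)=C=O | intermediate
7 | 4-methylpent-3-enoic acid | CC(C)=CCC(=O)O | starting material
8 | 1-(4-methylpent-3-enoyl)imidazole (not isolated) | CC(C)=CCC(=O)n1ccnc1 | intermediate
9 | N-methoxy-N,4-dimethylpent-3-enamide | CC(C)=CCC(=O)N(C)OC | intermediate
10 | ethynylmagnesium bromide | C#C[Mg]Br | starting material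
11 | bromomagnesium salt of the N-methoxy-N-methyl hemiaminal of 12 (not isolated, racemic at the new carbon) | C#CC(CC=C(C)C)(O[Mg]Br)N(C)OC | intermediate
12 | 6-methylhept-5-en-1-yn-3-one | C#CC(=O)CC=C(C)C | intermediate
13 | 9-{[(3R)-6-methylhept-5-en-1-yn-3-yl]oxy}-9-borabicyclo[3.3.1]nonane (not isolated) | C#C[C@H](OB1C2CCCC1CCC2)CC=C(C)C | intermediate
14 | (R)-6-methylhept-5-en-1-yn-3-ol | C#C[C@H](O)CC=C(C)C | intermediate
15 | (R)-tert-butyl[(6-methylhept-5-en-1-yn-3-yl)oxy]dimethylsilane | C#C[C@H](O[Si](C)(C)C(C)(C)C)CC=C(C)C | intermediate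
16 | tricarbonylchromium η4-complex of the (E)-dienylketene 4-[2,5-bis(methoxymethoxy)phenyl]-4-methoxy-2-[(1R)-1-(tert-butyldimethylsilyloxy)-4-methylpent-3-enyl]buta-1,3-dien-1-one (not isolated; π-bound Cr(CO)3 written as a separate fragment) | CC(C)(C)[Si](C)(C)O[C@H](CC=C(C)C)C(=C=O)/C=C(/OC)c1cc(OCOC)ccc1OCOC.O=C=[Cr](=C=O)=C=O | intermediate
17 | tricarbonylchromium η6-complex of 2-[(1R)-1-(tert-butyldimethylsilyloxy)-4-methylpent-3-enyl]-4-methoxy-5,8-bis(methoxymethoxy)naphthalen-1-ol (not isolated; π-bound Cr(CO)3 written as a separate fragment) | CC(C)(C)[Si](C)(C)O[C@H](CC=C(C)C)c1cc(OC)c2c(OCOC)ccc(OCOC)c2c1O.O=C=[Cr](=C=O)=C=O | intermediate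
18 | 2-[(1R)-1-(tert-butyldimethylsilyloxy)-4-methylpent-3-enyl]-5,8-bis(methoxymethoxy)naphthalene-1,4-dione | CC(C)(C)[Si](C)(C)O[C@H](CC=C(C)C)C1=CC(=O)c2c(OCOC)ccc(OCOC)c2C1=O | intermediate
19 | (R)-shikonin | O[C@H](CC=C(C)C)C1=CC(=O)c2c(O)ccc(O)c2C1=O | intermediate
20 | butyric acid | CCCC(=O)O | starting material
21 | butylshikonin, (1R)-1-(5,8-dihydroxy-1,4-dioxo-1,4-dihydronaphthalen-2-yl)-4-methylpent-3-enyl butanoate | CCCC(=O)O[C@H](CC=C(C)C)C1=CC(=O)c2c(O)ccc(O)c2C1=O | target

Total step count: 9. Longest linear sequence: 7 steps (steps 3, 4, 5, 6, 7, 8, 9, from 4-methylpent-3-enoic acid).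

Steps most likely to fail

1. Step 7. After alkyne insertion the vinylcarbene may cyclise onto the aryl ring without taking up CO, or the chelated ortho-alkoxy complex may insert the hindered propargylic ether so slowly that carbene decomposition wins. The fallback gives up ring construction and attaches the side chain to a preformed naphthalene. It sets out from Weinreb amide 9 and returns at quinone 18. Commercial naphthazarin is reduced with Na2S2O4 and alkylated (NaH, MOMCl, DMF) to 1,4,5,8-tetrakis(methoxymethoxy)naphthalene F1. Ortho-lithiation of F1 (n-BuLi, TMEDA, THF, 0 °C) and acylation with 9 should give 4-methyl-1-[1,4,5,8-tetrakis(methoxymethoxy)naphthalen-2-yl]pent-3-en-1-one F2. Reduction with (+)-B-chlorodiisopinocampheylborane should give the (R)-carbinol F3, which is silylated (TBSCl, imidazole) to the silyl ether F4. Oxidation of F4 with (NH4)2Ce(NO3)6 should give 18 together with its ring isomer, the 6-substituted 5,8-bis(methoxymethoxy)naphthalene-1,4-dione F5. Both are taken through step 8, because their deprotection products are the two tautomers of the one naphthazarin 19.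

2. Step 8. In aqueous acid the freed carbinol may ionise (loss of configuration) or add to the protonated prenyl alkene (cyclisation). The fallback reorders the end game so that the free alcohol never meets protic acid. It sets out from 18 and returns at target 21. HF·pyridine (THF, 0 °C) should remove only the silyl group to give the bis-acetal alcohol F6. Steglich esterification of F6 with butyric acid 20 (DCC, DMAP) should give the bis-acetal butanoate F7. Me2BBr (CH2Cl2, −78 °C, then aq. NaHCO3) should cleave the two aryl acetals of F7 under aprotic conditions and give 21 directly.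

3. Step 4. The terminal, β,γ-unsaturated ynone may take up the released amine in a conjugate addition, polymerise, or let its alkene migrate into conjugation before it is reduced. The fallback avoids the terminal ynone and changes the mode of asymmetric induction. It sets out from 9 and returns at alkynol 14. Lithium (trimethylsilyl)acetylide (THF, −78 °C) and 9 should give the silyl-capped ynone F8. Noyori transfer hydrogenation with RuCl[(R,R)-TsDPEN](p-cymene) in i-PrOH should give the (R)-propargylic alcohol F9. K2CO3 in MeOH removes the C-silyl group to give 14.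

Further compounds
F1 | step 7 | 1,4,5,8-tetrakis(methoxymethoxy)naphthalene | COCOc1ccc(OCOC)c2c(OCOC)ccc(OCOC)c12
F2 | step 7 | 4-methyl-1-[1,4,5,8-tetrakis(methoxymethoxy)naphthalen-2-yl]pent-3-en-1-one | CC(C)=CCC(=O)c1cc(OCOC)c2c(OCOC)ccc(OCOC)c2c1OCOC
F3 | step 7 | (1R)-4-methyl-1-[1,4,5,8-tetrakis(methoxymethoxy)naphthalen-2-yl]pent-3-en-1-ol | O[C@H](CC=C(C)C)c1cc(OCOC)c2c(OCOC)ccc(OCOC)c2c1OCOC
F4 | step 7 | tert-butyldimethylsilyl ether of F3 | CC(C)(C)[Si](C)(C)O[C@H](CC=C(C)C)c1cc(OCOC)c2c(OCOC)ccc(OCOC)c2c1OCOC
F5 | step 7 | 6-[(1R)-1-(tert-butyldimethylsilyloxy)-4-methylpent-3-enyl]-5,8-bis(methoxymethoxy)naphthalene-1,4-dione | CC(C)(C)[Si](C)(C)O[C@H](CC=C(C)C)c1cc(OCOC)c2C(=O)C=CC(=O)c2c1OCOC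
F6 | step 8 | 2-[(1R)-1-hydroxy-4-methylpent-3-enyl]-5,8-bis(methoxymethoxy)naphthalene-1,4-dione | O[C@H](CC=C(C)C)C1=CC(=O)c2c(OCOC)ccc(OCOC)c2C1=O
F7 | step 8 | (1R)-1-[5,8-bis(methoxymethoxy)-1,4-dioxo-1,4-dihydronaphthalen-2-yl]-4-methylpent-3-enyl butanoate | CCCC(=O)O[C@H](CC=C(C)C)C1=CC(=O)c2c(OCOC)ccc(OCOC)c2C1=O
F8 | step 4 | 6-methyl-1-(trimethylsilyl)hept-5-en-1-yn-3-one | C[Si](C)(C)C#CC(=O)CC=C(C)C
F9 | step 4 | (R)-6-methyl-1-(trimethylsilyl)hept-5-en-1-yn-3-ol | C[Si](C)(C)C#C[C@H](O)CC=C(C)C
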